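To repeat this run I want to know how much target stands at the end of the time, and why the flask stands still by then.

- why nothing more happens at 20 min, or that something still does (all of the starting material has reacted / forward and back rates have come level / it is still moving)
- the target standing at 20 min, as a percentage of the starting material charged

starting material 5.0 mM (in portions, 2); protic impurity 2.50 mM; time 20 min; the portions of starting material follow each other after 12 s, the first at the start

    starting material → intermediate (k1 = 0.087 s⁻¹)
    intermediate ⇌ target (K2 = 2.4, k2 = 0.087 s⁻¹)
    intermediate ⇌ isomer of the product (K3 = 5.7, k3 = 0.031 s⁻¹)
    starting material + protic impurity → quenched substrate (k4 = 63 L mol⁻¹ s⁻¹)

- the reaction counts as stopped when no species that holds the starting material changes by six tenths of a point or more over the second half of the time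
- run time (flask): 20 min

I reckon down a ladder of half-lives. On the top rung, with the impurity as charged, quenching takes the starting material with a half-life of 0.073 min, shorter than the 0.133 min of step 1, so quenching leads at the start. Next, the intermediate leaves towards the target with a forward half-life of 0.13 min, shorter than the 0.37 min towards the isomer, so an early reading should show target above its final level: kinetic against thermodynamic control. On the lowest rung, the way back from the isomer has a half-life of 2.12 min, and the run lasts 9.42 of those. I therefore take intermediate, target and isomer as level at the end, with the target holding 26.4 % of their sum.

That sum is the part of the charge that escapes quenching. Dividing the rate of quenching by the rate of step 1 cancels the starting material and the time, and leaves the impurity level over the crossover level, which is k1 over k4 as a fraction of the charge, 27.6 %. At that impurity level the two branches take equal shares; it is their selectivity factor written as an amount. The impurity is charged at 50.0 % of the starting material, above crossover.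

Since time has cancelled, the timing of the portions has gone too. The quenched part is the impurity charge times the fraction of it used. The escaped part is the crossover level times the logarithm of the impurity's charge over what remains of it. Once the starting material has reacted, together they make the whole charge of it. Solving in rounds, beginning from impurity used up, leaves 16.4 %, then 12.2 %, then 13.1 % of the impurity. So 43.4 % is quenched, 56.6 % escapes, and the target comes to 14.9 %. The run holds 151 half-lives of step 1, so I commit to the flask standing because the starting material has reacted away.

The forecast gives 14.9 % of target and, as the ending, forward and back rates have come level, with the mixture “fully equilibrated by 20 min”. On the target we agree; on the ending I differ.

The flask gives 14.9 % of target, and its ending is all of the starting material has reacted: starting material reads 0 % at 4.00 min. The impurity left in the flask at 20.0 min is 6.47 % of the charge of starting material, below the crossover level of 27.6 %. In the neighbour flask with 1.2 mM of starting material, crossover rises to 115 % of that smaller charge, and with 71 % of its impurity left the escaped part reckons to 39.5 %, hence 10.4 % of target. That neighbour flask stands at 10.4 %.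

(Its constants were set for the occasion; the flask was simulated.)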